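**Plan**

- Retrosynthesis: ring D (the lactol) is opened to a hydroxy aldehyde masked as silyl ether and dioxolane. The C–CH3 bond of the ring C carbinol and the CH2–CH bond joining the two-carbon linker to ring C are cut (methyl addition, aldol), leaving a ring A/B aldehyde and a ring C silyl enol ether. In ring A the bond between the CMe2-bearing ring-fusion carbon and the alkene CH is re-drawn, and the cyclobutane so formed is cut as an enone–alkene [2+2] adduct.
- Feature used: ring A (cycloheptene) shares two adjacent CH carbons with ring B (cyclopentane), and exactly three ring atoms (CMe2, the side-chain CH, the methyl-bearing alkene carbon) separate one of them from the alkene CH. That extra bond therefore turns ring A into a cyclobutane fused to a five-membered ring, the photoadduct of a 3-substituted cyclopent-2-enone (ring B) and a tethered vinyl carbinol.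
- Forward order: CMe2–furan acid → linker CH by auxiliary alkylation → vinyl carbinol → ring B enone from the furan → cyclobutane and five-membered ring by light → ring A by radical opening of the cyclobutane → aldol union with ring C (three steps from a silyloxycyclohexenone) → ring C carbinol → ring D on deprotection.
- Stereochemistry: the linker CH comes from an oxazolidinone auxiliary and steers the photocycloaddition (first ring-fusion CH; the second by hydrogen transfer to the convex face). The ring B carbinol comes from peracid attack anti to the cyclobutane. Ring C comes from (S)-4-silyloxycyclohex-2-enone (cuprate anti to oxygen, equatorial side chain, equatorial methyllithium attack). The lactol carbon is under thermodynamic control.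

Key step: step 13

Remarks on the chemistry:
- The lactol carbon of ring D epimerises through the open hydroxy aldehyde; the anomer drawn (equatorial hydroxyl) is taken as the one favoured at equilibrium.
- The carbinol carbon made in step 8 is drawn as the Felkin–Anh epimer; it becomes sp2 in step 18, so either epimer serves.
- Aldol adduct 39 (two new centres, left undefined) and enone 41 (drawn Z) are carried as mixtures that converge in step 26.

Ring letters: A = cycloheptene, B = cyclopentane, C = cyclohexane, D = lactol ring.

**Route**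

Step 1
Reactants: 1 2-methylfuran; 2 diethyl isopropylidenemalonate
Product: 5 diethyl 2-[2-(5-methylfuran-2-yl)propan-2-yl]propanedioate, via 5-methyl-2-furyllithium 3 (not isolated), via 5-methyl-2-furylmagnesium bromide 4 (not isolated)
Conditions: n-BuLi, THF, 0 °C → rt; MgBr2·OEt2, 0 °C; CuI (10 mol %), then 2, −30 → 0 °C; aq NH4Cl
Reagents that add atoms: none
Why: Copper-catalysed conjugate addition of the furyl Grignard reagent to the doubly activated alkylidene malonate (the classical route to tert-alkyl malonates) creates the quaternary CMe2 carbon on the furan, which is the latent 1,4-diketone of ring B.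

Step 2
Reactants: 5 diethyl 2-[2-(5-methylfuran-2-yl)propan-2-yl]propanedioate
Product: 7 3-methyl-3-(5-methylfuran-2-yl)butanoic acid, via substituted malonic acid 6 (not isolated)
Conditions: KOH, EtOH–H2O, 80 °C; aq HCl to pH 2, 0 °C; pyridine, 115 °C
Reagents that add atoms: potassium hydroxide, [K+].[OH-]
Why: Saponification followed by thermal decarboxylation of the monosubstituted malonic acid (malonic ester synthesis) leaves the acetic acid chain on the quaternary carbon, and the furan meets acid only briefly and cold.

Step 3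
Reactants: 7 3-methyl-3-(5-methylfuran-2-yl)butanoic acid; 8 (S)-4-benzyloxazolidin-2-one
Product: 10 (S)-4-benzyl-3-[3-methyl-3-(5-methylfuran-2-yl)butanoyl]oxazolidin-2-one, via mixed pivalic anhydride 9 (not isolated)
Conditions: PivCl, Et3N, THF, −20 °C; then LiCl, 8, −20 °C → rt
Reagents that add atoms: none
Why: N-Acylation of the oxazolidinone through the mixed pivalic anhydride, promoted by LiCl and triethylamine, takes place only at the less hindered acyl group.

Step 4
Reactants: 10 (S)-4-benzyl-3-[3-methyl-3-(5-methylfuran-2-yl)butanoyl]oxazolidin-2-one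
Product: 12 (S)-4-benzyl-3-[(S)-2-[2-(5-methylfuran-2-yl)propan-2-yl]pent-4-enoyl]oxazolidin-2-one, via sodium Z-enolate 11 (not isolated)
Conditions: NaN(SiMe3)2, THF, −78 °C; allyl iodide, −78 → −40 °C
Reagents that add atoms: allyl iodide, C=CCI
Why: Evans alkylation: the chelated (Z)-sodium enolate is shielded on one face by the benzyl group, so allyl iodide, the most reactive simple electrophile for an enolate next to a quaternary carbon, enters from the other face and sets the linker CH as (S).

Step 5
Reactants: 12 (S)-4-benzyl-3-[(S)-2-[2-(5-methylfuran-2-yl)propan-2-yl]pent-4-enoyl]oxazolidin-2-one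
Product: 14 (S)-4-benzyl-3-[(S)-2-[2-(5-methylfuran-2-yl)propan-2-yl]-4-oxobutanoyl]oxazolidin-2-one, via vicinal diol 13 (not isolated)
Conditions: OsO4 (2 mol %), NaIO4, 2,6-lutidine, dioxane–H2O (3:1), rt
Reagents that add atoms: sodium periodate, [Na+].[O-]I(=O)(=O)=O
Why: Lemieux–Johnson oxidation: OsO4 dihydroxylates the monosubstituted alkene much faster than the aromatic furan, and periodate cleaves the diol and reoxidises osmium, shortening the allyl group to the two-carbon aldehyde.

Step 6
Reactants: 14 (S)-4-benzyl-3-[(S)-2-[2-(5-methylfuran-2-yl)propan-2-yl]-4-oxobutanoyl]oxazolidin-2-one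
Product: 16 (S)-3-[2-(5-methylfuran-2-yl)propan-2-yl]oxolan-2-one, via hydroxy imide 15 (not isolated)
Conditions: NaBH4, THF–MeOH, −20 → 0 °C
Reagents that add atoms: none
Why: Borohydride reduces the aldehyde, and the resulting γ-alkoxide attacks the exocyclic imide carbonyl (5-exo-trig lactonisation), which releases the auxiliary for recovery without touching the α-stereocentre.

Step 7
Reactants: 16 (S)-3-[2-(5-methylfuran-2-yl)propan-2-yl]oxolan-2-one
Product: 17 (S)-5-hydroxy-3-[2-(5-methylfuran-2-yl)propan-2-yl]pentan-2-one (in equilibrium with its cyclic hemiketal)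
Conditions: MeLi (1.05 equiv), THF, −78 °C; aq NH4Cl
Reagents that add atoms: methyllithium, [Li]C
Why: Mono-addition of methyllithium to the γ-lactone: the tetrahedral lithium alkoxide survives at −78 °C until the quench and then opens to the hydroxy methyl ketone, and addition to the carbonyl should outrun deprotonation of the hindered α-CH.

Step 8
Reactants: 17 (S)-5-hydroxy-3-[2-(5-methylfuran-2-yl)propan-2-yl]pentan-2-one
Product: 18 (3S,4S)-3-methyl-4-[2-(5-methylfuran-2-yl)propan-2-yl]hex-1-ene-3,6-diol
Conditions: CH2=CHMgBr (3 equiv), LaCl3·2LiCl (0.3 equiv), THF, −78 → 0 °C; aq NH4Cl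
Reagents that add atoms: vinylmagnesium bromide, C=C[Mg]Br
Why: 1,2-Addition of the vinyl Grignard reagent to the methyl ketone (the first equivalent deprotonates the hydroxyl, LaCl3·2LiCl suppresses enolisation) is expected mainly in the Felkin–Anh sense, with the furyl-substituted quaternary carbon anti to the incoming nucleophile.

Step 9
Reactants: 18 (3S,4S)-3-methyl-4-[2-(5-methylfuran-2-yl)propan-2-yl]hex-1-ene-3,6-diol
Product: 19 (3S,4S)-3,6-bis(tert-butyldimethylsilyloxy)-3-methyl-4-[2-(5-methylfuran-2-yl)propan-2-yl]hex-1-ene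
Conditions: TBSOTf (3 equiv), 2,6-lutidine, CH2Cl2, 0 °C → rt
Reagents that add atoms: tert-butyldimethylsilyl triflate, CC(C)(C)[Si](C)(C)OS(=O)(=O)C(F)(F)F
Why: The silyl triflate with a hindered pyridine base silylates the primary and the hindered tertiary allylic alcohol in one operation, which keeps both oxygens from adding to the carbonyl groups unveiled in the next three steps.

Step 10
Reactants: 19 (3S,4S)-3,6-bis(tert-butyldimethylsilyloxy)-3-methyl-4-[2-(5-methylfuran-2-yl)propan-2-yl]hex-1-ene
Product: 20 (3Z,7S,8S)-8-(tert-butyldimethylsilyloxy)-7-[2-(tert-butyldimethylsilyloxy)ethyl]-6,6,8-trimethyldeca-3,9-diene-2,5-dione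
Conditions: NBS (1.05 equiv), NaHCO3, acetone–H2O (10:1), −20 °C
Reagents that add atoms: water, O
Why: Oxidative ring opening of the 2,5-dialkylfuran (bromination at an α-position, hydration, loss of bromide) gives the (Z)-ene-1,4-dione under cold buffered conditions that spare the vinyl group and both silyl ethers.

Step 11
Reactants: 20 (3Z,7S,8S)-8-(tert-butyldimethylsilyloxy)-7-[2-(tert-butyldimethylsilyloxy)ethyl]-6,6,8-trimethyldeca-3,9-diene-2,5-dione
Product: 21 (7S,8S)-8-(tert-butyldimethylsilyloxy)-7-[2-(tert-butyldimethylsilyloxy)ethyl]-6,6,8-trimethyldec-9-ene-2,5-dione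
Conditions: Zn dust, AcOH, rt
Reagents that add atoms: none
Why: Zinc in acetic acid reduces the electron-poor ene-dione double bond by electron transfer and leaves the isolated vinyl group and the silyl ethers untouched.

Step 12
Reactants: 21 (7S,8S)-8-(tert-butyldimethylsilyloxy)-7-[2-(tert-butyldimethylsilyloxy)ethyl]-6,6,8-trimethyldec-9-ene-2,5-dione
Product: 23 3-[(3S,4S)-4-(tert-butyldimethylsilyloxy)-3-[2-(tert-butyldimethylsilyloxy)ethyl]-2,4-dimethylhex-5-en-2-yl]cyclopent-2-en-1-one, via cyclic ketol 22 (not isolated)
Conditions: KOH (2%), MeOH, 50 °C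
Reagents that add atoms: none
Why: Intramolecular aldol condensation: only the enolate of the terminal methyl ketone can reach the other carbonyl through a five-membered transition state, so cyclodehydration gives the 3-substituted cyclopent-2-enone and no regioisomer.

Step 13
Reactants: 23 3-[(3S,4S)-4-(tert-butyldimethylsilyloxy)-3-[2-(tert-butyldimethylsilyloxy)ethyl]-2,4-dimethylhex-5-en-2-yl]cyclopent-2-en-1-one
Product: 24 angular tricyclic photoadduct (cyclopentanone and silyloxycyclopentane each cis-fused to a central cyclobutane; silyloxyethyl chain on the convex face)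
Conditions: hν (366 nm, Pyrex), degassed CH2Cl2 (0.01 M), 0 °C
Reagents that add atoms: none
Why: Excitation of the 3-alkylcyclopentenone and intersystem crossing give the triplet enone, whose β-carbon (the future ring-fusion carbon next to CMe2) attacks the internal vinyl carbon to give a 1,4-biradical that, after spin inversion, collapses between the enone α-carbon and the terminal CH2, so that the sacrificial bond and the ring-fusion CH–CH2 bond of ring A are formed. The closest known reaction type is the intramolecular enone–alkene [2+2] photocycloaddition of 3-(pent-4-enyl)cycloalk-2-enones, which gives fused (straight) cyclobutanes. The five-membered carbocycle closes 5-exo-trig at the vinyl group (three-atom tether, rule of five), and the cyclobutane then closes by radical recombination, necessarily cis-fused to both five-membered rings. The quaternary carbon and the cyclobutane CH are set in the first bond formation by the linker stereocentre, whose silyloxyethyl chain takes the convex side of the forming bicyclo[3.2.0]heptane, and the α-CH follows from the cis fusion of the cyclobutane. The step needs straight rather than crossed regioselectivity, which the three-atom tether secures, and face selectivity on the enone, which the linker CH between two fully substituted carbons secures; the silyl ethers do not absorb at this wavelength.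

Step 14
Reactants: 24 angular tricyclic photoadduct
Product: 25 exocyclic methylene analogue of 24 (C=CH2 in place of C=O)
Conditions: Ph3PCH3Br, KOtBu, PhMe, rt → 80 °C
Reagents that add atoms: methyltriphenylphosphonium bromide, C[P+](c1ccccc1)(c1ccccc1)c1ccccc1.[Br-]
Why: Wittig methylenation of the cyclopentanone is safe under base because the only stereocentre α to the carbonyl is a cyclobutane bridgehead and cannot epimerise.

Step 15
Reactants: 25 exocyclic methylene analogue of 24
Product: 26 spiro-epoxide (oxygen cis to the ring-fusion hydrogen next to the spiro carbon)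
Conditions: mCPBA, NaHCO3, CH2Cl2, 0 °C
Reagents that add atoms: meta-chloroperbenzoic acid, OOC(=O)c1cccc(Cl)c1
Why: Prilezhaev epoxidation of the exocyclic alkene from the exo face of the bicyclo[3.2.0]heptane unit, anti to the cyclobutane methylene on the neighbouring carbon, places oxygen cis to the ring-fusion hydrogen and so fixes the configuration of the future ring B carbinol.

Step 16
Reactants: 26 spiro-epoxide
Product: 27 epoxy diol (primary and tertiary hydroxyl free)
Conditions: TBAF (4 equiv), THF, rt → 50 °C
Reagents that add atoms: none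
Why: Fluoride-mediated desilylation frees both alcohols under basic conditions that the epoxide tolerates.

Step 17
Reactants: 27 epoxy diol
Product: 28 epoxy bis(methyl oxalate)
Conditions: ClC(O)CO2Me (3 equiv), DMAP, pyridine, CH2Cl2, 0 °C → rt
Reagents that add atoms: methyl chlorooxoacetate, COC(=O)C(Cl)=O
Why: Acylation with the highly electrophilic oxalyl monochloride under DMAP catalysis esterifies the hindered tertiary alcohol as well as the primary one.

Step 18
Reactants: 28 epoxy bis(methyl oxalate)
Product: 29 cis-fused bicyclo[5.3.0]decene (rings A and B) with spiro-epoxide and primary methyl oxalate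
Conditions: Bu3SnH (syringe pump), AIBN, PhMe (0.003 M), 110 °C
Reagents that add atoms: none
Why: Barton–McCombie-type reduction of the tertiary methyl oxalate gives the tertiary radical beside the cyclobutane, whose β-scission of the ring bond to the quaternary carbon (cyclobutylcarbinyl radical fragmentation) gives the trisubstituted alkene of ring A and the tertiary ring-fusion radical, slow addition of the hydride at 110 °C leaving time for a radical formed by opening of the other cyclobutane bond to re-close and drain through this more stable radical, which then takes hydrogen on its convex face, anti to the ring A methylene on the neighbouring carbon, to give the cis ring fusion, while the primary oxalate and the epoxide do not react.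

Step 19
Reactants: 29 cis-fused bicyclo[5.3.0]decene epoxide oxalate
Product: 30 (1S,3aS,5R,8aS)-5-(2-hydroxyethyl)-1,4,4,6-tetramethyl-1,2,3,3a,4,5,8,8a-octahydroazulen-1-ol
Conditions: LiAlH4, THF, 0 °C → rt
Reagents that add atoms: none
Why: LiAlH4 opens the 1,1-disubstituted epoxide by SN2 attack of hydride at its methylene carbon, which gives the methyl carbinol with oxygen where the peracid placed it, and reduces the primary oxalate to the alcohol.

Step 20
Reactants: 30 (1S,3aS,5R,8aS)-5-(2-hydroxyethyl)-1,4,4,6-tetramethyl-1,2,3,3a,4,5,8,8a-octahydroazulen-1-ol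
Product: 31 2-[(1S,3aS,5R,8aS)-1-hydroxy-1,4,4,6-tetramethyl-1,2,3,3a,4,5,8,8a-octahydroazulen-5-yl]acetaldehyde
Conditions: TEMPO (10 mol %), PhI(OAc)2, CH2Cl2, rt
Reagents that add atoms: none
Why: Oxoammonium (TEMPO) oxidation is selective for the primary alcohol and stops at the aldehyde, leaving the tertiary alcohol and the trisubstituted alkene untouched.

Step 21
Reactants: 32 (S)-4-(tert-butyldimethylsilyloxy)cyclohex-2-en-1-one
Product: 33 tert-butyldimethyl{[(1S,2S)-2-methyl-4-(trimethylsilyloxy)cyclohex-3-en-1-yl]oxy}silane
Conditions: Me2CuLi (from MeLi and CuI), TMSCl, THF–Et2O, −78 °C; Et3N, aq NaHCO3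
Reagents that add atoms: methyllithium, [Li]C; chlorotrimethylsilane, C[Si](C)(C)Cl
Why: Conjugate addition of the Gilman cuprate anti to the γ-silyloxy group with in situ O-silylation of the enolate brings in the ring C methyl carbon, and the new methyl stereocentre is removed in the next step.

Step 22
Reactants: 33 tert-butyldimethyl{[(1S,2S)-2-methyl-4-(trimethylsilyloxy)cyclohex-3-en-1-yl]oxy}silane
Product: 34 (S)-4-(tert-butyldimethylsilyloxy)-3-methylcyclohex-2-en-1-one
Conditions: Pd(OAc)2 (1.05 equiv), MeCN, rt
Reagents that add atoms: none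
Why: Saegusa–Ito oxidation: the silyl enol ether gives an oxa-π-allylpalladium species that loses β-hydride from the methyl-bearing carbon and returns the enone with the methyl group at the β-position.

Step 23
Reactants: 34 (S)-4-(tert-butyldimethylsilyloxy)-3-methylcyclohex-2-en-1-one; 35 2-(2-bromoethyl)-1,3-dioxolane
Product: 37 tert-butyl{[(1S,2S)-2-[2-(1,3-dioxolan-2-yl)ethyl]-2-methyl-4-(trimethylsilyloxy)cyclohex-3-en-1-yl]oxy}dimethylsilane, via dioxolanylethylmagnesium bromide 36 (not isolated)
Conditions: 35, Mg, THF, 25 °C; then CuBr·SMe2 (20 mol %), TMSCl, 34, THF, −78 → −40 °C; Et3N, aq NaHCO3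
Reagents that add atoms: chlorotrimethylsilane, C[Si](C)(C)Cl
Why: Copper-catalysed conjugate addition of the Grignard reagent, accelerated by TMSCl, occurs anti to the neighbouring silyloxy group and so sets the quaternary carbon with methyl cis and the three-carbon chain trans to oxygen, while silylation stores the enolate regiospecifically.

Step 24
Reactants: 37 ring C silyl enol ether; 31 ring A/B aldehyde
Product: 39 aldol adduct (β-hydroxy ketone joining the linker to ring C), via lithium enolate 38 (not isolated)
Conditions: 37 (2.5 equiv), MeLi, THF, 0 °C; then 31, −78 °C; aq NH4Cl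
Reagents that add atoms: none
Why: Methyllithium cleaves the silyl enol ether to the lithium enolate with its double bond fixed towards the carbon next to the quaternary centre, and aldol addition to aldehyde 31 joins the two halves at the future ring C CH, the first equivalent of enolate merely deprotonating the tertiary hydroxyl.

Step 25
Reactants: 39 aldol adduct
Product: 41 alkylidene ketone (enone between the linker CH and ring C), via β-acetoxy ketone 40 (not isolated)
Conditions: Ac2O, DMAP, Et3N, CH2Cl2, 0 °C; then DBU, 40 °C
Reagents that add atoms: none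
Why: Acetylation of the secondary aldol hydroxyl (the hindered tertiary hydroxyl is left) and E1cB elimination with DBU complete an aldol condensation to the alkylidene ketone.

Step 26
Reactants: 41 alkylidene ketone
Product: 42 saturated ring C ketone with equatorial side chain
Conditions: [(Ph3P)CuH]6, H2O (5 equiv), PhMe, rt
Reagents that add atoms: none
Why: Conjugate reduction by the copper hydride hexamer (hydride to the β-carbon, protonation of the copper enolate by water) saturates only the enone, and the proton enters the enolate carbon anti to the axial methyl group on the neighbouring quaternary carbon, which places the side chain equatorial, the arrangement also favoured at equilibrium.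

Step 27
Reactants: 42 saturated ring C ketone
Product: 43 silyl- and dioxolane-protected target (ring C methyl carbinol)
Conditions: MeLi (4 equiv), LaCl3·2LiCl (0.3 equiv), THF, −78 °C; aq NH4Cl
Reagents that add atoms: methyllithium, [Li]C
Why: In this 1,2-addition axial approach to the ring C ketone is blocked by the syn-axial methyl group on the quaternary carbon, so the methyl group enters equatorially and the new hydroxyl is axial, cis to that methyl group as in the target, while the excess reagent covers the free tertiary hydroxyl of ring B.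

Step 28
Reactants: 43 protected target
Product: 45 CNP0167351.1, via open hydroxy aldehyde 44 (not isolated)
Conditions: HCl (1 M aq)–THF (1:2), rt
Reagents that add atoms: water, O
Why: Aqueous acid cleaves the silyl ether and hydrolyses the dioxolane, and the hydroxy aldehyde closes spontaneously to the six-membered lactol (ring D, trans-fused to ring C), whose anomeric carbon equilibrates to the equatorial hydroxyl drawn.

**Compound list**

1 | 2-methylfuran | Cc1ccco1 | starting material
2 | diethyl isopropylidenemalonate | CCOC(=O)C(=C(C)C)C(=O)OCC | starting material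
3 | 5-methyl-2-furyllithium (not isolated) | [Li]c1ccc(C)o1 | intermediate
4 | 5-methyl-2-furylmagnesium bromide (not isolated) | Cc1ccc(o1)[Mg]Br | intermediate
5 | diethyl 2-[2-(5-methylfuran-2-yl)propan-2-yl]propanedioate | CCOC(=O)C(C(=O)OCC)C(C)(C)c1ccc(C)o1 | intermediate
6 | 2-[2-(5-methylfuran-2-yl)propan-2-yl]propanedioic acid (not isolated) | OC(=O)C(C(=O)O)C(C)(C)c1ccc(C)o1 | intermediate
7 | 3-methyl-3-(5-methylfuran-2-yl)butanoic acid | Cc1ccc(o1)C(C)(C)CC(=O)O | intermediate
8 | (S)-4-benzyloxazolidin-2-one | O=C1N[C@@H](Cc2ccccc2)CO1 | starting material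
9 | 3-methyl-3-(5-methylfuran-2-yl)butanoic pivalic anhydride (not isolated) | Cc1ccc(o1)C(C)(C)CC(=O)OC(=O)C(C)(C)C | intermediate
10 | (S)-4-benzyl-3-[3-methyl-3-(5-methylfuran-2-yl)butanoyl]oxazolidin-2-one | Cc1ccc(o1)C(C)(C)CC(=O)N1[C@@H](Cc2ccccc2)COC1=O | intermediate
11 | sodium (Z)-enolate of 10 (not isolated) | Cc1ccc(o1)C(C)(C)/C=C(\[O-])N1[C@@H](Cc2ccccc2)COC1=O.[Na+] | intermediate
12 | (S)-4-benzyl-3-[(S)-2-[2-(5-methylfuran-2-yl)propan-2-yl]pent-4-enoyl]oxazolidin-2-one | Cc1ccc(o1)C(C)(C)[C@H](CC=C)C(=O)N1[C@@H](Cc2ccccc2)COC1=O | intermediate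
13 | 4,5-dihydroxypentanoyl imide from 12 (both carbinol epimers; not isolated) | Cc1ccc(o1)C(C)(C)[C@H](CC(O)CO)C(=O)N1[C@@H](Cc2ccccc2)COC1=O | intermediate
14 | (S)-4-benzyl-3-[(S)-2-[2-(5-methylfuran-2-yl)propan-2-yl]-4-oxobutanoyl]oxazolidin-2-one | Cc1ccc(o1)C(C)(C)[C@H](CC=O)C(=O)N1[C@@H](Cc2ccccc2)COC1=O | intermediate
15 | (S)-4-benzyl-3-[(S)-4-hydroxy-2-[2-(5-methylfuran-2-yl)propan-2-yl]butanoyl]oxazolidin-2-one (not isolated) | Cc1ccc(o1)C(C)(C)[C@H](CCO)C(=O)N1[C@@H](Cc2ccccc2)COC1=O | intermediate
16 | (S)-3-[2-(5-methylfuran-2-yl)propan-2-yl]oxolan-2-one | Cc1ccc(o1)C(C)(C)[C@@H]1CCOC1=O | intermediate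
17 | (S)-5-hydroxy-3-[2-(5-methylfuran-2-yl)propan-2-yl]pentan-2-one | Cc1ccc(o1)C(C)(C)[C@H](CCO)C(C)=O | intermediate
18 | (3S,4S)-3-methyl-4-[2-(5-methylfuran-2-yl)propan-2-yl]hex-1-ene-3,6-diol | Cc1ccc(o1)C(C)(C)[C@H](CCO)[C@@](C)(O)C=C | intermediate
19 | (3S,4S)-3,6-bis(tert-butyldimethylsilyloxy)-3-methyl-4-[2-(5-methylfuran-2-yl)propan-2-yl]hex-1-ene | Cc1ccc(o1)C(C)(C)[C@H](CCO[Si](C)(C)C(C)(C)C)[C@@](C)(O[Si](C)(C)C(C)(C)C)C=C | intermediate
20 | (3Z,7S,8S)-8-(tert-butyldimethylsilyloxy)-7-[2-(tert-butyldimethylsilyloxy)ethyl]-6,6,8-trimethyldeca-3,9-diene-2,5-dione | CC(=O)/C=C\C(=O)C(C)(C)[C@H](CCO[Si](C)(C)C(C)(C)C)[C@@](C)(O[Si](C)(C)C(C)(C)C)C=C | intermediate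
21 | (7S,8S)-8-(tert-butyldimethylsilyloxy)-7-[2-(tert-butyldimethylsilyloxy)ethyl]-6,6,8-trimethyldec-9-ene-2,5-dione | CC(=O)CCC(=O)C(C)(C)[C@H](CCO[Si](C)(C)C(C)(C)C)[C@@](C)(O[Si](C)(C)C(C)(C)C)C=C | intermediate
22 | 3-hydroxycyclopentanone aldol adduct of 21 (ring carbinol undefined; not isolated) | O=C1CCC(O)(C1)C(C)(C)[C@H](CCO[Si](C)(C)C(C)(C)C)[C@@](C)(O[Si](C)(C)C(C)(C)C)C=C | intermediate
23 | 3-[(3S,4S)-4-(tert-butyldimethylsilyloxy)-3-[2-(tert-butyldimethylsilyloxy)ethyl]-2,4-dimethylhex-5-en-2-yl]cyclopent-2-en-1-one | O=C1C=C(CC1)C(C)(C)[C@H](CCO[Si](C)(C)C(C)(C)C)[C@@](C)(O[Si](C)(C)C(C)(C)C)C=C | intermediate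
24 | angular tricyclic photoadduct: cyclopentanone, central cyclobutane, bis-silylated cyclopentane | O=C1CC[C@@]23[C@@H]1C[C@@H]2[C@](C)(O[Si](C)(C)C(C)(C)C)[C@@H](CCO[Si](C)(C)C(C)(C)C)C3(C)C | intermediate
25 | exocyclic methylene analogue of 24 | C=C1CC[C@@]23[C@@H]1C[C@@H]2[C@](C)(O[Si](C)(C)C(C)(C)C)[C@@H](CCO[Si](C)(C)C(C)(C)C)C3(C)C | intermediate
26 | spiro-epoxide of 25 (oxygen cis to the adjacent ring-fusion hydrogen) | C1O[C@]12CC[C@@]34[C@@H]2C[C@@H]3[C@](C)(O[Si](C)(C)C(C)(C)C)[C@@H](CCO[Si](C)(C)C(C)(C)C)C4(C)C | intermediate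
27 | epoxy diol | C1O[C@]12CC[C@@]34[C@@H]2C[C@@H]3[C@](C)(O)[C@@H](CCO)C4(C)C | intermediate
28 | epoxy bis(methyl oxalate) | C1O[C@]12CC[C@@]34[C@@H]2C[C@@H]3[C@](C)(OC(=O)C(=O)OC)[C@@H](CCOC(=O)C(=O)OC)C4(C)C | intermediate
29 | cis-fused ring A/B spiro-epoxide with primary methyl oxalate | CC1=CC[C@H]2[C@H](CC[C@]23OC3)C(C)(C)[C@@H]1CCOC(=O)C(=O)OC | intermediate
30 | (1S,3aS,5R,8aS)-5-(2-hydroxyethyl)-1,4,4,6-tetramethyl-1,2,3,3a,4,5,8,8a-octahydroazulen-1-ol | CC1=CC[C@H]2[C@H](CC[C@]2(C)O)C(C)(C)[C@@H]1CCO | intermediate
31 | 2-[(1S,3aS,5R,8aS)-1-hydroxy-1,4,4,6-tetramethyl-1,2,3,3a,4,5,8,8a-octahydroazulen-5-yl]acetaldehyde | CC1=CC[C@H]2[C@H](CC[C@]2(C)O)C(C)(C)[C@@H]1CC=O | intermediate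
32 | (S)-4-(tert-butyldimethylsilyloxy)cyclohex-2-en-1-one | O=C1C=C[C@@H](O[Si](C)(C)C(C)(C)C)CC1 | starting material
33 | tert-butyldimethyl{[(1S,2S)-2-methyl-4-(trimethylsilyloxy)cyclohex-3-en-1-yl]oxy}silane | C[Si](C)(C)OC1=C[C@H](C)[C@@H](O[Si](C)(C)C(C)(C)C)CC1 | intermediate
34 | (S)-4-(tert-butyldimethylsilyloxy)-3-methylcyclohex-2-en-1-one | O=C1C=C(C)[C@@H](O[Si](C)(C)C(C)(C)C)CC1 | intermediate
35 | 2-(2-bromoethyl)-1,3-dioxolane | BrCCC1OCCO1 | starting material
36 | [2-(1,3-dioxolan-2-yl)ethyl]magnesium bromide (not isolated) | Br[Mg]CCC1OCCO1 | intermediate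
37 | tert-butyl{[(1S,2S)-2-[2-(1,3-dioxolan-2-yl)ethyl]-2-methyl-4-(trimethylsilyloxy)cyclohex-3-en-1-yl]oxy}dimethylsilane | C[Si](C)(C)OC1=C[C@](C)(CCC2OCCO2)[C@@H](O[Si](C)(C)C(C)(C)C)CC1 | intermediate
38 | lithium enolate from 37 (not isolated) | [Li+].[O-]C1=C[C@](C)(CCC2OCCO2)[C@@H](O[Si](C)(C)C(C)(C)C)CC1 | intermediate
39 | aldol adduct of 31 and 38 (carbinol and ring C α-carbon undefined) | CC1=CC[C@H]2[C@H](CC[C@]2(C)O)C(C)(C)[C@@H]1CC(O)C1C(=O)CC[C@H](O[Si](C)(C)C(C)(C)C)[C@@]1(C)CCC1OCCO1 | intermediate
40 | β-acetoxy ketone from 39 (not isolated) | CC1=CC[C@H]2[C@H](CC[C@]2(C)O)C(C)(C)[C@@H]1CC(OC(C)=O)C1C(=O)CC[C@H](O[Si](C)(C)C(C)(C)C)[C@@]1(C)CCC1OCCO1 | intermediate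
41 | alkylidene ketone (drawn as the Z isomer) | CC1=CC[C@H]2[C@H](CC[C@]2(C)O)C(C)(C)[C@@H]1C/C=C1\C(=O)CC[C@H](O[Si](C)(C)C(C)(C)C)[C@@]1(C)CCC1OCCO1 | intermediate
42 | saturated ring C ketone with equatorial side chain | CC1=CC[C@H]2[C@H](CC[C@]2(C)O)C(C)(C)[C@@H]1CC[C@@H]1C(=O)CC[C@H](O[Si](C)(C)C(C)(C)C)[C@@]1(C)CCC1OCCO1 | intermediate
43 | protected target (ring C methyl carbinol; silyl ether and dioxolane in place) | CC1=CC[C@H]2[C@H](CC[C@]2(C)O)C(C)(C)[C@@H]1CC[C@@H]1[C@](C)(O)CC[C@H](O[Si](C)(C)C(C)(C)C)[C@@]1(C)CCC1OCCO1 | intermediate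
44 | open hydroxy aldehyde form of the target (not isolated) | CC1=CC[C@H]2[C@H](CC[C@]2(C)O)C(C)(C)[C@@H]1CC[C@@H]1[C@](C)(O)CC[C@H](O)[C@@]1(C)CCC=O | intermediate
45 | CNP0167351.1 | CC1=CC[C@H]2[C@H](CC[C@]2(C)O)C(C)(C)[C@@H]1CC[C@H]1[C@]2(C)CC[C@@H](O)O[C@H]2CC[C@@]1(C)O | target

**Count**

Total steps: 28. Longest linear sequence: 25 steps (steps 1–20, then 24–28); the ring C branch is steps 21–23.

**Steps most likely to fail**

1. Step 18, β-scission at the wrong cyclobutane bond. The radical carbon lies in the five-membered ring that contains the bond to be broken, so the outer CH–CH2 bond overlaps better with the radical orbital, while the wanted inner bond gives the more stable tertiary radical. If the kinetically opened primary radical is reduced before it re-closes, a spiro-cyclopentene forms instead of ring A. The fallback sets out from 24 and comes back at 30. It activates the inner bond from the cyclopentanone side, where that bond is exocyclic and well aligned. IBX (DMSO, 70 °C) dehydrogenates 24 to the tricyclic cyclopentenone F1, which makes the inner bond allylic. TBAF gives the enone diol F2 and methyl chlorooxoacetate the enone bis(methyl oxalate) F3. Bu3SnH/AIBN then opens the inner bond to a radical delocalised over the enone, and DBU brings the double bond into conjugation to give the cis-fused hydroazulenone F4. [(Ph3P)CuH]6 reduces the enone to the saturated ketone oxalate F5, K2CO3 in MeOH frees the hydroxy ketone F6, and Ph3P=CH2 gives the methylene alcohol F7. Mukaiyama hydration (Co(acac)2, PhSiH3, O2) prefers the 1,1-disubstituted alkene over the hindered ring A alkene and brings oxygen to the convex face, giving diol 30.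

2. Step 13, poor facial selectivity in the first bond formation. The bulky tertiary silyl ether may compete with the linker chain for the convex face of the forming bicycle. The fallback sets out from 23 and comes back at 27. It irradiates the free diol, in which the carbinol oxygen is the smallest group on the tether so that methyl and chain can both lie on the convex face. TBAF buffered with AcOH gives the diol enone F8, irradiation as in step 13 the photoadduct diol F9, Wittig methylenation with excess ylide the methylene diol F10, and mCPBA the epoxy diol 27.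

3. Step 15, peracid approach from the cyclobutane face. The gem-dimethyl carbon on the quaternary centre may screen the exo face and lead to the wrong carbinol configuration. The fallback sets out from 24 and comes back at 26. It builds the epoxide from the ketone with a carbon nucleophile, which enters from the face the peracid would take and so leaves oxygen on the other face. PhSCH2Li adds to 24 to give the β-hydroxy sulfide F11; S-methylation with Me3OBF4 and aqueous NaOH close the epoxide 26.

**Further compounds**

F1 | step 18 | tricyclic cyclopentenone from 24 (C=C between the two ring B methylene carbons) | O=C1C=C[C@@]23[C@@H]1C[C@@H]2[C@](C)(O[Si](C)(C)C(C)(C)C)[C@@H](CCO[Si](C)(C)C(C)(C)C)C3(C)C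
F2 | step 18 | enone diol | O=C1C=C[C@@]23[C@@H]1C[C@@H]2[C@](C)(O)[C@@H](CCO)C3(C)C
F3 | step 18 | enone bis(methyl oxalate) | O=C1C=C[C@@]23[C@@H]1C[C@@H]2[C@](C)(OC(=O)C(=O)OC)[C@@H](CCOC(=O)C(=O)OC)C3(C)C
F4 | step 18 | cis-fused hydroazulenone (conjugated enone in ring B, primary methyl oxalate) | CC1=CC[C@H]2[C@H](C=CC2=O)C(C)(C)[C@@H]1CCOC(=O)C(=O)OC
F5 | step 18 | saturated cis-fused ketone oxalate | CC1=CC[C@H]2[C@H](CCC2=O)C(C)(C)[C@@H]1CCOC(=O)C(=O)OC
F6 | step 18 | hydroxy ketone | CC1=CC[C@H]2[C@H](CCC2=O)C(C)(C)[C@@H]1CCO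
F7 | step 18 | methylene alcohol | CC1=CC[C@H]2[C@H](CCC2=C)C(C)(C)[C@@H]1CCO
F8 | step 13 | diol enone (desilylated 23) | O=C1C=C(CC1)C(C)(C)[C@H](CCO)[C@@](C)(O)C=C
F9 | step 13 | photoadduct diol | O=C1CC[C@@]23[C@@H]1C[C@@H]2[C@](C)(O)[C@@H](CCO)C3(C)C
F10 | step 13 | methylene diol | C=C1CC[C@@]23[C@@H]1C[C@@H]2[C@](C)(O)[C@@H](CCO)C3(C)C
F11 | step 15 | β-hydroxy sulfide from 24 (hydroxyl cis to the adjacent ring-fusion hydrogen) | O[C@@]1(CSc2ccccc2)CC[C@@]34[C@@H]1C[C@@H]3[C@](C)(O[Si](C)(C)C(C)(C)C)[C@@H](CCO[Si](C)(C)C(C)(C)C)C4(C)C
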